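The trap in a flask that slows is to carry its last rate forward: the last two readings of the north-east run, carried on to 18 min, give 0.453 M of target, more than the 0.400 M of substrate charged.

| flask | substrate | catalyst | target | time |
|---|---|---|---|---|
| north-east | 0.400 M | 8.00 × 10⁻⁴ M |  |  |
| east | 0.160 M | 8.00 × 10⁻⁴ M |  |  |
| south-west | 0.400 M | 8.00 × 10⁻⁴ M | 0.120 M |  |
| south-east | 0.400 M | 8.00 × 10⁻⁴ M |  | 18 min |

| north-east run: time / min | north-east run: [target] / M | east run: time / min | east run: [target] / M | south-west run: time / min | south-west run: [target] / M |
|---|---|---|---|---|---|
| 0.29 | 0.017 | 0.29 | 0.015 | 0.29 | 0.136 |
| 0.46 | 0.034 | 0.46 | 0.029 | 0.46 | 0.140 |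
| 0.73 | 0.055 | 0.73 | 0.039 | 0.73 | 0.150 |
| 1.2 | 0.071 | 1.2 | 0.045 | 1.2 | 0.175 |
| 1.8 | 0.103 | 1.8 | 0.065 | 1.8 | 0.194 |
| 2.9 | 0.143 | 2.9 | 0.087 | 2.9 | 0.224 |
| 4.6 | 0.195 | 4.6 | 0.113 | 4.6 | 0.267 |
| 7.3 | 0.247 | 7.3 | 0.135 | 7.3 | 0.324 |

(scatter of a reading: 0.003 M)

- Overall: substrate -> target, with catalyst as catalyst.
- Constant volume, constant temperature.
- Bound and free are read together.
- An order is taken over about fifteen percent of the charge, up and down.

* order of the initial rate in [substrate], near the charge of the north-east run, the rate being that where two percent of its substrate are target (one fixed amount of target, the same in the runs compared)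
* the east run starts with 0.240 M less of substrate than the north-east run, and with no target. Compared where both hold the same amount of substrate, once fifteen percent of what the east run was charged with has turned into target, is the east run faster, slower or alike (within a tenth)?
* target in the south-east run at 18 min, as a share of the substrate charged

The south-east run has the north-east charge, so I took the north-east readings as its early life and reckoned the small thing, the substrate still left. The last two north-east readings give 9.29 min for τ, the draining time: substrate left divided by rate, the pseudo-first-order time constant. Up to 0.73 min the north-east readings give 4.94 min. The south-west run, charged with target, already reads 8.51 min by 1.2 min, longer than that, so I assumed τ follows target, on a straight line through the two north-east values.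

At 7.3 min the north-east reading leaves 0.153 M of substrate, and I started the south-east run's last stretch from there. On my assumed line τ grows beyond 9.29 min, so holding it there drains too fast; that leaves 0.0484 M at 18 min and gives, on that assumption, an upper bound on the target of 87.9 %. The line's end value, with the charge wholly turned, is 13.3 min; holding that leaves 0.0685 M, a bound from below at 82.9 %. The line's τ halfway down the stretch, 10.9 min, tightens this to my figure of 85.6 %.

The forecast gave an order of 0.35, the east run faster, and 88 %, from “Extrapolating north-east from 7.3 to 18 min”; that share stands at my upper edge, above my figure.

The south-east run reached 85.9 %, with the order at 0.29 and the east run faster.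

    catalyst + substrate → target + catalyst (1056 /M/min)
    catalyst + substrate ⇌ idle catalyst-substrate complex, settled at all times (7.570 /M)
    catalyst + target ⇌ catalyst-product complex, settled at all times (24.20 /M)

At equal substrate, once 15 % of the east charge has turned, the east run's rate is 3.2 times the north-east rate. Reckoned from the north-east reading at 7.3 min, the south-east draining time averaged 10.7 min up to 18 min, longer than 9.29 min and shorter than 13.3 min. In the east run, between a quarter and half of its charge turned, at 0.872 min and 2.42 min, the draining time averaged 3.82 min.

Readings and results were generated by integration for substances that don't exist, noise included.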